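Ring A is closed by an anionic annulation whose ring-forming event is the C2–C3 bond. The precursor is a monocyclic ring B silyl enol ether from (R)-carvone that carries a C(CH3)2CO2CH3 arm (C4, C3) on C5. Its enolate, nucleophilic at the future ring-fusion carbon C10, adds to phenyl vinyl sulfone (C1–C2); the resulting C2 sulfonyl carbanion then acylates the C3 ester, giving C10–C1, the C10 quaternary centre and C2–C3 in one operation. The step exploits that C10 is α to the ring B carbonyl C9 and that C3 is flanked by non-enolisable C4. The isopropenyl group steers C5 and C10, then becomes the C7=C8 bond.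

Key step: step 2

Remark on locants: labdane numbering of the target is used throughout. Ring A = C1, C2, C3, C4, C5, C10; ring B = C5 to C10; side chain C11 to C15 with C16 the methyl on C13; C17 on C8; C18 and C19 on C4; C20 on C10. α and β refer to the usual drawing with C20 β.

Assumption: methyl hydrogen (R)-3-methylglutarate (16) is bought as the single enantiomer (it is the product of enzymatic half-hydrolysis of dimethyl 3-methylglutarate). C2 of 6 and 7, and the peroxy carbon of 9, are stereochemically undefined and inconsequential.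

Step 1
Reactants: 1 (R)-carvone; 2 1-methoxy-2-methyl-1-(trimethylsilyloxy)prop-1-ene
Product: 3 silyl enol ether methyl 2-methyl-2-[(1R,5R)-2-methyl-5-(prop-1-en-2-yl)-3-(trimethylsilyloxy)cyclohex-2-en-1-yl]propanoate
Conditions: Tf2NH (1 mol %), toluene, −78 °C; Et3N; concentrate
Reagents that add atoms: none
Why: Mukaiyama–Michael addition, in which the silyl-activated enone is attacked at C5 by the ketene silyl acetal anti to the isopropenyl group (axial attack on the half-chair with the C7 substituent pseudo-equatorial), which sets C5 and delivers the regiodefined C9–C10 silyl enol ether by silyl transfer.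

Step 2
Reactants: 3 silyl enol ether; 4 phenyl vinyl sulfone
Product: 7 β-keto sulfone 2-(phenylsulfonyl)-7α-(prop-1-en-2-yl)-4,4,10β-trimethyl-5α-decalin-3,9-dione, via potassium enolate 5 (not isolated), via potassio sulfone 6 (not isolated)
Conditions: KOt-Bu (1.05 equiv), THF, −20 °C; 4 (1.0 equiv), −78 → 23 °C; AcOH
Reagents that add atoms: none
Why: KOt-Bu cleaves the O–Si bond to give the regiodefined tetrasubstituted potassium enolate 5, which adds in a Michael reaction to phenyl vinyl sulfone to forge C10–C1 and leave an α-sulfonyl carbanion at C2 (6); this carbanion attacks the C3 methyl ester in a Claisen (Dieckmann-type) acylation that forms C2–C3 and expels methoxide, which deprotonates the β-keto sulfone and makes the sequence irreversible. The closest known reaction types are the Michael-initiated ring closure (Michael–Claisen annulation) and the Dieckmann-type cyclisation of sulfonyl carbanions onto esters, including α,α-dimethyl esters. Ring A (C1, C2, C3, C4, C5, C10) closes in a 6-exo-trig mode. The new quaternary stereocentre C10 is controlled by the adjacent C5 substituent: the acceptor approaches the enolate face anti to the bulky C(CH3)2CO2CH3 group (the usual 2,3-trans outcome of conjugate addition–alkylation on carvone), which places C1 α and C20 β and so leads to the trans-fused decalin, while C2 is epimerisable and is erased in step 3. The step needs acylation by C2 to win over paths that begin with proton transfer from C8 to C2; closure of a C8 enolate onto the C3 ester would give a bicyclo[2.2.2]octanedione that cannot be stabilised by bridgehead enolisation, so it should revert and only the fused β-keto sulfone is drained from the equilibrium, and the use of one equivalent of sulfone limits double addition.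

Step 3
Reactants: 7 β-keto sulfone
Product: 8 7α-(prop-1-en-2-yl)-4,4,10β-trimethyl-5α-decalin-3,9-dione
Conditions: Al(Hg), THF/H2O (9:1), 0 → 23 °C
Reagents that add atoms: none
Why: Reductive desulfonylation, in which electron transfer from aluminium amalgam cleaves the C2–S bond activated by the C3 carbonyl while the hindered ketones and the alkene should be untouched, so that the C2 stereocentre disappears.

Step 4
Reactants: 8 diketone
Product: 11 4,4,10β-trimethyl-5α-decal-7-ene-3,9-dione, via methoxy hydroperoxide 9 (not isolated), via C7 acetate 10 (not isolated)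
Conditions: O3, CH2Cl2/MeOH (4:1), −78 °C; Ac2O, Et3N, DMAP, 0 → 23 °C; DBU, 23 °C
Reagents that add atoms: none
Why: Ozonolysis in methanol gives the α-methoxy hydroperoxide, whose peracetate undergoes Criegee rearrangement with retention to the C7 acetate, and E1cB loss of acetate from this β-acetoxy ketone places the double bond at C7=C8 in conjugation with C9=O.

Step 5
Reactants: 11 enedione
Product: 12 3β-hydroxy-4,4,10β-trimethyl-5α-decal-7-en-9-one
Conditions: NaBH4, MeOH/CH2Cl2, −40 °C
Reagents that add atoms: none
Why: Chemoselective hydride reduction, since the saturated C3 ketone is attacked faster than the conjugated and more hindered C9 enone, and axial delivery from the α face, away from the β-axial methyl groups on C4 and C10, should give the equatorial 3β-alcohol.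

Step 6
Reactants: 12 hydroxy enone
Product: 13 3β-hydroxy-8-(hydroxymethyl)-4,4,10β-trimethyl-5α-decal-7-en-9-one
Conditions: HCHO (37% aq.), imidazole, NaHCO3 (1 M aq.), THF, 23 °C
Reagents that add atoms: formaldehyde, C=O
Why: Morita–Baylis–Hillman reaction, in which imidazole adds reversibly to C7, the C8 enolate is hydroxymethylated and the catalyst is expelled, installing C17 on C8 without moving the C7=C8 bond.

Step 7
Reactants: 13 hydroxymethyl enone
Product: 14 8-(hydroxymethyl)-9-methylidene-4,4,10β-trimethyl-5α-decal-7-en-3β-ol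
Conditions: Zn, CH2Br2, TiCl4, THF; then 13, CH2Cl2, 0 → 23 °C
Reagents that add atoms: dibromomethane, BrCBr
Why: Takai–Lombardo methylenation, whose non-basic zinc–titanium methylene reagent should olefinate the hindered, γ-enolisable C9 ketone without enolisation or conjugate addition and tolerates free hydroxyl groups, giving the exocyclic C9=C11 bond.

Step 8
Reactants: 14 diene diol
Product: 15 3β,17-bis(triethylsilyl) ether of 14
Conditions: TESCl, imidazole, DMAP (cat.), DMF, 23 °C
Reagents that add atoms: chlorotriethylsilane, CC[Si](Cl)(CC)CC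
Why: Silylation of both hydroxyls, so that neither a free allylic alcohol nor an allylic borinate is exposed to zerovalent palladium in step 10.

Step 9
Reactants: 16 (3R)-5-methoxy-3-methyl-5-oxopentanoic acid
Product: 17 methyl (3S)-4-iodo-3-methylbutanoate
Conditions: PhI(OAc)2, I2, cyclohexane, hν, 80 °C
Reagents that add atoms: iodine, [I][I]
Why: Hunsdiecker-type iododecarboxylation, in which the acyl hypoiodite loses CO2 and the primary radical is trapped by iodine; the C13 stereocentre is not involved and becomes S only through a change of CIP priorities.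

Step 10
Reactants: 15 bis-silyl diene; 17 iodide
Product: 20 methyl (13R)-3β,17-dihydroxylabd-7-en-15-oate, via alkylborane 18 (not isolated), via silylated ester 19 (not isolated)
Conditions: 9-BBN, THF, 23 → 40 °C; 17, Pd(OAc)2 (5 mol %), PCy3 (10 mol %), K3PO4·H2O, THF, 23 °C; then HCl (1 M)/MeOH, 0 °C
Reagents that add atoms: none
Why: Hydroboration places boron on the terminal C11 and hydrogen on C9 from the α face, opposite the axial C20 methyl, which sets C9 (H α, side chain β); the B-alkyl-9-BBN then undergoes Suzuki–Miyaura alkyl–alkyl coupling with the primary iodide under a bulky electron-rich phosphine that suppresses β-hydride elimination, and dilute acid removes both silyl groups.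

Step 11
Reactants: 20 diol ester
Product: 21 methyl (13R)-17-acetoxy-3β-hydroxylabd-7-en-15-oate (target)
Conditions: Ac2O (1.1 equiv), pyridine, CH2Cl2, −20 °C
Reagents that add atoms: acetic anhydride, CC(=O)OC(C)=O
Why: Acylation, in which the primary allylic C17 hydroxyl should react much faster than the secondary C3 hydroxyl next to the gem-dimethyl carbon, so that only the 17-acetate forms.

Compound list

1 | (R)-carvone, (5R)-2-methyl-5-(prop-1-en-2-yl)cyclohex-2-en-1-one | CC1=CC[C@H](CC1=O)C(C)=C | starting material
2 | 1-methoxy-2-methyl-1-(trimethylsilyloxy)prop-1-ene | COC(=C(C)C)O[Si](C)(C)C | starting material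
3 | methyl 2-methyl-2-[(1R,5R)-2-methyl-5-(prop-1-en-2-yl)-3-(trimethylsilyloxy)cyclohex-2-en-1-yl]propanoate (ester arm on C5 trans to the C7 isopropenyl) | C[Si](C)(C)OC1=C(C)[C@H](C(C)(C)C(=O)OC)C[C@@H](C(C)=C)C1 | intermediate
4 | phenyl vinyl sulfone | C=CS(=O)(=O)c1ccccc1 | starting material
5 | potassium enolate corresponding to 3 (O–K on C9, C9=C10 enolate) | [K]OC1=C(C)[C@H](C(C)(C)C(=O)OC)C[C@@H](C(C)=C)C1 | intermediate
6 | C2-potassio derivative of methyl 2-methyl-2-[(1R,2S,5R)-2-methyl-3-oxo-2-[2-(phenylsulfonyl)ethyl]-5-(prop-1-en-2-yl)cyclohexyl]propanoate (sulfonylethyl chain on C10 trans to the C5 arm) | O=C1C[C@H](C(C)=C)C[C@@H](C(C)(C)C(=O)OC)[C@]1(C)CC([K])S(=O)(=O)c1ccccc1 | intermediate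
7 | 2-(phenylsulfonyl)-7α-(prop-1-en-2-yl)-4,4,10β-trimethyl-5α-decalin-3,9-dione (trans-fused, C2 epimers) | O=C1C[C@H](C(C)=C)C[C@H]2C(C)(C)C(=O)C(S(=O)(=O)c3ccccc3)C[C@]12C | intermediate
8 | 7α-(prop-1-en-2-yl)-4,4,10β-trimethyl-5α-decalin-3,9-dione | O=C1C[C@H](C(C)=C)C[C@H]2C(C)(C)C(=O)CC[C@]12C | intermediate
9 | 7α-(1-hydroperoxy-1-methoxyethyl)-4,4,10β-trimethyl-5α-decalin-3,9-dione | O=C1C[C@H](C(C)(OC)OO)C[C@H]2C(C)(C)C(=O)CC[C@]12C | intermediate
10 | 7α-acetoxy-4,4,10β-trimethyl-5α-decalin-3,9-dione | O=C1C[C@H](OC(C)=O)C[C@H]2C(C)(C)C(=O)CC[C@]12C | intermediate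
11 | 4,4,10β-trimethyl-5α-decal-7-ene-3,9-dione | O=C1C=CC[C@H]2C(C)(C)C(=O)CC[C@]12C | intermediate
12 | 3β-hydroxy-4,4,10β-trimethyl-5α-decal-7-en-9-one | O=C1C=CC[C@H]2C(C)(C)[C@@H](O)CC[C@]12C | intermediate
13 | 3β-hydroxy-8-(hydroxymethyl)-4,4,10β-trimethyl-5α-decal-7-en-9-one | O=C1C(CO)=CC[C@H]2C(C)(C)[C@@H](O)CC[C@]12C | intermediate
14 | 8-(hydroxymethyl)-9-methylidene-4,4,10β-trimethyl-5α-decal-7-en-3β-ol | C=C1C(CO)=CC[C@H]2C(C)(C)[C@@H](O)CC[C@]12C | intermediate
15 | 3β-(triethylsilyloxy)-8-[(triethylsilyloxy)methyl]-9-methylidene-4,4,10β-trimethyl-5α-decal-7-ene | C=C1C(CO[Si](CC)(CC)CC)=CC[C@H]2C(C)(C)[C@@H](O[Si](CC)(CC)CC)CC[C@]12C | intermediate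
16 | (3R)-5-methoxy-3-methyl-5-oxopentanoic acid (methyl hydrogen (R)-3-methylglutarate) | COC(=O)C[C@H](C)CC(=O)O | starting material
17 | methyl (3S)-4-iodo-3-methylbutanoate | COC(=O)C[C@H](C)CI | intermediate
18 | B-alkyl-9-borabicyclo[3.3.1]nonane from 15 (boron on C11, H on C9 α) | C1CCC2CCCC1B2C[C@H]1C(CO[Si](CC)(CC)CC)=CC[C@H]2C(C)(C)[C@@H](O[Si](CC)(CC)CC)CC[C@]12C | intermediate
19 | methyl (13R)-3β,17-bis(triethylsilyloxy)labd-7-en-15-oate | COC(=O)C[C@H](C)CC[C@H]1C(CO[Si](CC)(CC)CC)=CC[C@H]2C(C)(C)[C@@H](O[Si](CC)(CC)CC)CC[C@]12C | intermediate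
20 | methyl (13R)-3β,17-dihydroxylabd-7-en-15-oate | COC(=O)C[C@H](C)CC[C@H]1C(CO)=CC[C@H]2C(C)(C)[C@@H](O)CC[C@]12C | intermediate
21 | methyl (13R)-17-acetoxy-3β-hydroxylabd-7-en-15-oate, i.e. methyl (3R)-5-[(1R,4aR,6S,8aR)-2-(acetoxymethyl)-6-hydroxy-5,5,8a-trimethyl-1,4,4a,5,6,7,8,8a-octahydronaphthalen-1-yl]-3-methylpentanoate | COC(=O)C[C@H](C)CC[C@H]1C(COC(C)=O)=CC[C@H]2C(C)(C)[C@@H](O)CC[C@]12C | target

Total step count: 11. Longest linear sequence: 10 steps (steps 1 to 8, 10 and 11); step 9 is the side branch.

Steps most likely to fail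

1. Step 2. The C2 carbanion may be quenched by proton transfer from C8 and the resulting ketone enolate may add a second sulfone, or acylation of the hindered C3 ester may be too slow. The fallback sets out from 3 and comes back at 8. Potassium enolate 5, made as in the main route, would be alkylated with methyl bromoacetate to the keto diester F1. LiAlH4 would reduce both esters and the ketone to the triol F2. I2, PPh3 and imidazole should convert only the unhindered primary hydroxyl on C2 into the iodo diol F3. Dess–Martin periodinane would oxidise the neopentyl primary and the C9 secondary alcohol to the iodo keto aldehyde F4. SmI2/HMPA would then close ring A at the same C2–C3 bond by an intramolecular Barbier addition of the alkylsamarium to the aldehyde, giving the hydroxy ketone F5. Dess–Martin oxidation of F5 gives 8.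

2. Step 10. Oxidative addition of the β-branched primary iodide may be slow and β-hydride elimination may consume the alkylpalladium species, and facial selectivity in the hydroboration may be incomplete. The fallback sets out from 15 and comes back at 19. The same alkylborane 18 would be coupled (Pd(PPh3)4, K3PO4, THF) at the CH2 terminus of methyl (E)-4-bromo-3-methylbut-2-enoate, an allylic bromide that adds readily to zerovalent palladium, to give the unsaturated ester F6. Copper hydride-catalysed asymmetric conjugate reduction (CuCl, NaOt-Bu, p-tol-BINAP, polymethylhydrosiloxane, toluene) would then set C13 by catalyst control. The ligand antipode would be chosen on a model enoate to give 13R. The product is 19.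

3. Step 7. Steric shielding of the C9 carbonyl by the quaternary C10 and the substituted C8 may leave the methylenation incomplete. The fallback sets out from 13 and comes back at 14. The small and strongly nucleophilic (trimethylsilyl)methyllithium, with CeCl3 in THF at −78 °C, would add to C9 to give the β-hydroxysilane F7. KH in THF would then induce Peterson elimination to 14.

Further compounds

F1 | step 2 | methyl 2-[(1R,2S,5R)-2-(2-methoxy-2-oxoethyl)-2-methyl-3-oxo-5-(prop-1-en-2-yl)cyclohexyl]-2-methylpropanoate | O=C1C[C@H](C(C)=C)C[C@@H](C(C)(C)C(=O)OC)[C@]1(C)CC(=O)OC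
F2 | step 2 | 2-(2-hydroxyethyl)-3-(1-hydroxy-2-methylpropan-2-yl)-2-methyl-5-(prop-1-en-2-yl)cyclohexan-1-ol (carbinol epimers at C9, other centres as in F1) | OC1C[C@H](C(C)=C)C[C@@H](C(C)(C)CO)[C@]1(C)CCO
F3 | step 2 | 3-(1-hydroxy-2-methylpropan-2-yl)-2-(2-iodoethyl)-2-methyl-5-(prop-1-en-2-yl)cyclohexan-1-ol (carbinol epimers at C9) | OC1C[C@H](C(C)=C)C[C@@H](C(C)(C)CO)[C@]1(C)CCI
F4 | step 2 | 2-[2-(2-iodoethyl)-2-methyl-3-oxo-5-(prop-1-en-2-yl)cyclohexyl]-2-methylpropanal (centres as in F1) | O=C1C[C@H](C(C)=C)C[C@@H](C(C)(C)C=O)[C@]1(C)CCI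
F5 | step 2 | 3β-hydroxy-7α-(prop-1-en-2-yl)-4,4,10β-trimethyl-5α-decalin-9-one | O=C1C[C@H](C(C)=C)C[C@H]2C(C)(C)[C@@H](O)CC[C@]12C
F6 | step 10 | methyl (13E)-3β,17-bis(triethylsilyloxy)labda-7,13-dien-15-oate | COC(=O)/C=C(\C)CC[C@H]1C(CO[Si](CC)(CC)CC)=CC[C@H]2C(C)(C)[C@@H](O[Si](CC)(CC)CC)CC[C@]12C
F7 | step 7 | 8-(hydroxymethyl)-4,4,10β-trimethyl-9-[(trimethylsilyl)methyl]-5α-decal-7-ene-3β,9-diol (C9 epimers) | C[Si](C)(C)CC1(O)C(CO)=CC[C@H]2C(C)(C)[C@@H](O)CC[C@]12C
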